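**Retrosynthetic overview**
1. Target 40 ⇐ global desilylation ⇐ allylic sulfone alkylation and Pd-mediated desulfonylation joining chroman bromide 21 (C9') to the C30 sulfone 36 (C10').
2. 36 ⇐ (E)-allylic tertiary alcohol 31 ⇐ reductive epoxide opening of adduct 28; 28 ⇐ α-selective carbonyl allylation of epoxy aldehyde 26 (C15) by the allylbarium from chloride 24 (C15), which forms C21'–C22'.
3. 21 ⇐ chroman 18; the pyran ring is the only ring made (the benzene ring is bought), closed by Pd-catalysed aryl C–O coupling of tertiary alcohol 17, itself from B-alkyl Suzuki coupling of 15 with dihalide 10.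
4. Both stereocentres come from Sharpless epoxidation (L-(+)-tartrate) of farnesol-derived allylic alcohols; every side-chain carbon comes from (2E,6E)-farnesol, the arene from 2,3-dimethylphenol.

Assumption: the SMILES is read as (2S) at the chroman carbon and (S) at the side-chain carbinol, side-chain carbons are called C1' (on C2) to C32', and (2E,6E)-farnesol of high isomeric purity is taken as the commercial terpene source.

**Route**

Step 1
Reactants: 1 (2E,6E)-farnesol
Product: 2 (2E,6E)-farnesyl acetate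
Conditions: Ac2O, pyridine, DMAP (cat.), CH2Cl2, 0 °C → rt
Reagents that add atoms: acetic anhydride CC(=O)OC(C)=O
Why: DMAP-catalysed O-acylation masks the C1 hydroxyl as an allylic acetate, which also deactivates the neighbouring 2,3-alkene towards the allylic oxidation that follows.

Step 2
Reactants: 2 (2E,6E)-farnesyl acetate
Product: 3 (2E,6E,10E)-12-hydroxy-3,7,11-trimethyldodeca-2,6,10-trienyl acetate
Conditions: SeO2 (0.3 equiv), t-BuOOH (70% aq., 3 equiv), salicylic acid (cat.), CH2Cl2, 0 °C → rt; unreacted 2 recycled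
Reagents that add atoms: tert-butyl hydroperoxide CC(C)(C)OO
Why: SeO2-catalysed allylic oxidation (ene reaction then [2,3]-sigmatropic shift) attacks the most electron-rich terminal alkene and hydroxylates its (E)-methyl group selectively.

Step 3
Reactants: 4 2,3-dimethylphenol
Product: 5 2,3-dimethyl-4-nitrosophenol
Conditions: NaNO2, conc. HCl, EtOH/H2O, 0 °C
Reagents that add atoms: sodium nitrite [Na+].[O-]N=O
Why: Electrophilic aromatic nitrosation takes place para to the hydroxyl group, the most activated free position.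

Step 4
Reactants: 5 2,3-dimethyl-4-nitrosophenol
Product: 6 4-amino-2,3-dimethylphenol
Conditions: H2 (1 atm), Pd/C (5%), MeOH, rt
Reagents that add atoms: none
Why: Catalytic hydrogenation reduces the nitroso group (quinone monoxime tautomer) cleanly to the primary amine.

Step 5
Reactants: 6 4-amino-2,3-dimethylphenol
Product: 7 2,3-dimethyl-4-[tri(propan-2-yl)silyloxy]aniline
Conditions: i-Pr3SiCl, imidazole, DMF, rt
Reagents that add atoms: chlorotri(propan-2-yl)silane CC(C)[Si](Cl)(C(C)C)C(C)C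
Why: Imidazole-mediated silylation takes the phenol oxygen selectively over the aniline nitrogen and installs a base-stable, fluoride-labile protecting group.

Step 6
Reactants: 7 2,3-dimethyl-4-[tri(propan-2-yl)silyloxy]aniline
Product: 8 6-iodo-2,3-dimethyl-4-[tri(propan-2-yl)silyloxy]aniline
Conditions: N-iodosuccinimide (1.05 equiv), MeCN, 0 °C, dark
Reagents that add atoms: N-iodosuccinimide O=C1CCC(=O)N1I
Why: Electrophilic aromatic iodination is steered by the strongly activating amino group to its only free ortho position, the other ring hydrogen being shielded by the bulky silyl ether.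

Step 7
Reactants: 8 6-iodo-2,3-dimethyl-4-[tri(propan-2-yl)silyloxy]aniline
Product: 10 (4-bromo-5-iodo-2,3-dimethylphenoxy)tri(propan-2-yl)silane, via arenediazonium bromide 9 (not isolated)
Conditions: t-BuONO (1.5 equiv), CuBr2 (1.2 equiv), MeCN, 0 → 50 °C
Reagents that add atoms: copper dibromide Br[Cu]Br
Why: Non-aqueous Sandmeyer bromodediazoniation replaces the amino group by bromine while the silyl ether and the aryl iodide survive.

Step 8
Reactants: 3 (2E,6E,10E)-12-hydroxy-3,7,11-trimethyldodeca-2,6,10-trienyl acetate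
Product: 11 (2E,6E,10E)-12-acetoxy-2,6,10-trimethyldodeca-2,6,10-trienyl pivalate
Conditions: t-BuCOCl, pyridine, DMAP (cat.), CH2Cl2, 0 °C → rt
Reagents that add atoms: pivaloyl chloride CC(C)(C)C(Cl)=O
Why: Acylation of the new primary allylic alcohol gives a hindered ester that will outlast the acetate and all later basic and organometallic steps of the chroman synthesis.

Step 9
Reactants: 11 (2E,6E,10E)-12-acetoxy-2,6,10-trimethyldodeca-2,6,10-trienyl pivalate
Product: 12 (2E,6E,10E)-12-hydroxy-2,6,10-trimethyldodeca-2,6,10-trienyl pivalate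
Conditions: K2CO3 (0.2 equiv), MeOH, 0 °C
Reagents that add atoms: none
Why: Base-catalysed transesterification removes the unhindered acetate far faster than the pivalate and frees the allylic alcohol needed to direct the epoxidation.

Step 10
Reactants: 12 (2E,6E,10E)-12-hydroxy-2,6,10-trimethyldodeca-2,6,10-trienyl pivalate
Product: 13 (2E,6E)-9-[(2S,3S)-3-(hydroxymethyl)-2-methyloxiran-2-yl]-2,6-dimethylnona-2,6-dienyl pivalate
Conditions: Ti(OiPr)4 (0.1 equiv), diethyl L-(+)-tartrate (0.12 equiv), t-BuOOH (2 equiv, anhydrous), 4 Å molecular sieves, CH2Cl2, −20 °C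
Reagents that add atoms: tert-butyl hydroperoxide CC(C)(C)OO
Why: Sharpless asymmetric epoxidation touches only the alkene of the allylic alcohol and, with the L-(+)-tartrate ligand, sets the quaternary carbon that becomes chroman C2 as (S) in about 95% ee.

Step 11
Reactants: 13 (2E,6E)-9-[(2S,3S)-3-(hydroxymethyl)-2-methyloxiran-2-yl]-2,6-dimethylnona-2,6-dienyl pivalate
Product: 14 (2E,6E)-9-[(2S,3R)-3-(iodomethyl)-2-methyloxiran-2-yl]-2,6-dimethylnona-2,6-dienyl pivalate
Conditions: I2, PPh3, imidazole, CH2Cl2, 0 °C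
Reagents that add atoms: iodine II
Why: Appel-type iodination converts the primary alcohol into the iodide by SN2 without opening the epoxide, the stereocentres being untouched (the descriptor change is only a priority change).

Step 12
Reactants: 14 (2E,6E)-9-[(2S,3R)-3-(iodomethyl)-2-methyloxiran-2-yl]-2,6-dimethylnona-2,6-dienyl pivalate
Product: 15 (2E,6E,10S)-10-hydroxy-2,6,10-trimethyldodeca-2,6,11-trienyl pivalate
Conditions: Zn dust (activated), EtOH, 60 °C
Reagents that add atoms: none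
Why: Zinc insertion into the carbon–iodine bond and β-elimination (reductive epoxide opening) give the vinyl carbinol with the tertiary C–O bond intact, so the (S) centre is carried over unchanged.

Step 13
Reactants: 15 (2E,6E,10S)-10-hydroxy-2,6,10-trimethyldodeca-2,6,11-trienyl pivalate; 10 (4-bromo-5-iodo-2,3-dimethylphenoxy)tri(propan-2-yl)silane
Product: 17 (2E,6E,10S)-12-[2-bromo-3,4-dimethyl-5-[tri(propan-2-yl)silyloxy]phenyl]-10-hydroxy-2,6,10-trimethyldodeca-2,6-dienyl pivalate, via B-alkyl-9-BBN borane 16 (not isolated)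
Conditions: 9-BBN (1.5 equiv), THF, 0 °C → rt; then 10, PdCl2(dppf) (5 mol%), aq. K3PO4 (3 equiv), DMF, 45 °C
Reagents that add atoms: none
Why: 9-BBN hydroborates only the monosubstituted vinyl group (anti-Markovnikov) and the B-alkyl borane undergoes Suzuki–Miyaura coupling at the aryl iodide much faster than at the flanked aryl bromide, the free tertiary hydroxyl being tolerated.

Step 14
Reactants: 17 (2E,6E,10S)-12-[2-bromo-3,4-dimethyl-5-[tri(propan-2-yl)silyloxy]phenyl]-10-hydroxy-2,6,10-trimethyldodeca-2,6-dienyl pivalate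
Product: 18 (2E,6E)-2,6-dimethyl-9-[(2S)-2,7,8-trimethyl-6-[tri(propan-2-yl)silyloxy]chroman-2-yl]nona-2,6-dienyl pivalate
Conditions: Pd(OAc)2 (5 mol%), 2-(di-tert-butylphosphino)-1,1'-binaphthyl (6 mol%), Cs2CO3 (1.5 equiv), toluene, 80 °C
Reagents that add atoms: none
Why: Palladium-catalysed intramolecular aryl etherification (Buchwald–Hartwig type C–O coupling) of a tertiary alkoxide, which has no β-hydride pathway, closes the chroman ring without touching the alkyl C–O bond, so C2 stays (S).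

Step 15
Reactants: 18 (2E,6E)-2,6-dimethyl-9-[(2S)-2,7,8-trimethyl-6-[tri(propan-2-yl)silyloxy]chroman-2-yl]nona-2,6-dienyl pivalate
Product: 19 (2E,6E)-2,6-dimethyl-9-[(2S)-2,7,8-trimethyl-6-[tri(propan-2-yl)silyloxy]chroman-2-yl]nona-2,6-dien-1-ol
Conditions: iBu2AlH (2.5 equiv), CH2Cl2, −78 °C; aq. KNaC4H4O6
Reagents that add atoms: none
Why: Hydride reduction cleaves the pivalate to the primary allylic alcohol while the aryl silyl ether and the alkenes are inert.

Step 16
Reactants: 19 (2E,6E)-2,6-dimethyl-9-[(2S)-2,7,8-trimethyl-6-[tri(propan-2-yl)silyloxy]chroman-2-yl]nona-2,6-dien-1-ol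
Product: 21 [(2S)-2-[(3E,7E)-9-bromo-4,8-dimethylnona-3,7-dienyl]-2,7,8-trimethylchroman-6-yl]oxy-tri(propan-2-yl)silane, via allylic mesylate 20 (not isolated)
Conditions: MsCl, Et3N, THF, −40 °C; then LiBr (4 equiv), −40 → 0 °C; used crude
Reagents that add atoms: lithium bromide [Li+].[Br-]
Why: Mesylation followed by SN2 displacement with bromide gives the primary allylic bromide without allylic transposition or loss of (E) geometry.

Step 17
Reactants: 3 (2E,6E,10E)-12-hydroxy-3,7,11-trimethyldodeca-2,6,10-trienyl acetate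
Product: 22 (2E,6E,10E)-12-chloro-3,7,11-trimethyldodeca-2,6,10-trienyl acetate
Conditions: N-chlorosuccinimide, Me2S, CH2Cl2, −40 → 0 °C
Reagents that add atoms: N-chlorosuccinimide O=C1CCC(=O)N1Cl
Why: Corey–Kim chlorination converts the primary allylic alcohol into the chloride by SN2 without allylic rearrangement and leaves the acetate alone.

Step 18
Reactants: 22 (2E,6E,10E)-12-chloro-3,7,11-trimethyldodeca-2,6,10-trienyl acetate
Product: 23 (2E,6E,10E)-12-chloro-3,7,11-trimethyldodeca-2,6,10-trien-1-ol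
Conditions: iBu2AlH (2.2 equiv), CH2Cl2, −78 °C; aq. KNaC4H4O6
Reagents that add atoms: none
Why: Low-temperature hydride reduction removes the acetate, which would not survive an organobarium reagent, without displacing the allylic chloride.

Step 19
Reactants: 23 (2E,6E,10E)-12-chloro-3,7,11-trimethyldodeca-2,6,10-trien-1-ol
Product: 24 tert-butyl-[(2E,6E,10E)-12-chloro-3,7,11-trimethyldodeca-2,6,10-trienoxy]diphenylsilane
Conditions: t-BuPh2SiCl, imidazole, CH2Cl2, 0 °C → rt
Reagents that add atoms: tert-butyl(chloro)diphenylsilane CC(C)(C)[Si](Cl)(c1ccccc1)c1ccccc1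
Why: Silylation gives a robust ether without acidic or electrophilic sites, compatible with the allylbarium chemistry of step 22.

Step 20
Reactants: 1 (2E,6E)-farnesol
Product: 25 [(2S,3S)-3-[(3E)-4,8-dimethylnona-3,7-dienyl]-3-methyloxiran-2-yl]methanol
Conditions: Ti(OiPr)4 (0.1 equiv), diethyl L-(+)-tartrate (0.12 equiv), t-BuOOH (2 equiv, anhydrous), 4 Å molecular sieves, CH2Cl2, −20 °C
Reagents that add atoms: tert-butyl hydroperoxide CC(C)(C)OO
Why: Sharpless asymmetric epoxidation with the L-(+)-tartrate ligand epoxidises only the 2,3-alkene and sets the future carbinol carbon C24' as (S) in about 95% ee.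

Step 21
Reactants: 25 [(2S,3S)-3-[(3E)-4,8-dimethylnona-3,7-dienyl]-3-methyloxiran-2-yl]methanol
Product: 26 (2R,3S)-3-[(3E)-4,8-dimethylnona-3,7-dienyl]-3-methyloxirane-2-carbaldehyde
Conditions: Dess–Martin periodinane (1.3 equiv), NaHCO3, CH2Cl2, 0 °C → rt; used at once
Reagents that add atoms: none
Why: Buffered Dess–Martin oxidation gives the non-enolisable α,β-epoxy aldehyde without epimerisation or epoxide opening (the R descriptor is only a priority change).

Step 22
Reactants: 24 tert-butyl-[(2E,6E,10E)-12-chloro-3,7,11-trimethyldodeca-2,6,10-trienoxy]diphenylsilane; 26 (2R,3S)-3-[(3E)-4,8-dimethylnona-3,7-dienyl]-3-methyloxirane-2-carbaldehyde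
Product: 28 (3E,7E,11E)-13-[tert-butyl(diphenyl)silyl]oxy-1-[(2S,3S)-3-[(3E)-4,8-dimethylnona-3,7-dienyl]-3-methyloxiran-2-yl]-3,7,11-trimethyltrideca-3,7,11-trien-1-ol (C1 epimers), via allylbarium chloride 27 (not isolated)
Conditions: BaI2 (1.7 equiv), LiC12H10 (lithium biphenylide, 3.4 equiv), THF, rt; 24 (1.5 equiv), −78 °C, 30 min; 26 (1 equiv), −78 °C, 30 min; aq. NH4Cl at −78 °C
Reagents that add atoms: none
Why: In this allylbarium carbonyl allylation, finely divided barium inserts into the allylic chloride at −78 °C to give a configurationally stable (E)-allylbarium that adds to the aldehyde through its unsubstituted α-carbon, forming C21'–C22' with the trisubstituted (E)-alkene retained, while the new carbinol forms as an epimer mixture (Felkin–Anh anti isomer major) that does not matter because this carbon becomes sp2 in step 24.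

Step 23
Reactants: 28 (3E,7E,11E)-13-[tert-butyl(diphenyl)silyl]oxy-1-[(2S,3S)-3-[(3E)-4,8-dimethylnona-3,7-dienyl]-3-methyloxiran-2-yl]-3,7,11-trimethyltrideca-3,7,11-trien-1-ol
Product: 29 (3E,7E,11E)-13-[tert-butyl(diphenyl)silyl]oxy-1-[(2S,3S)-3-[(3E)-4,8-dimethylnona-3,7-dienyl]-3-methyloxiran-2-yl]-3,7,11-trimethyltrideca-3,7,11-trienyl methanesulfonate (C1 epimers)
Conditions: MsCl (1.5 equiv), Et3N (2 equiv), CH2Cl2, −20 → 0 °C
Reagents that add atoms: methanesulfonyl chloride CS(Cl)(=O)=O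
Why: Sulfonylation through the sulfene turns the secondary hydroxyl into a leaving group without disturbing the neighbouring epoxide.

Step 24
Reactants: 29 (3E,7E,11E)-13-[tert-butyl(diphenyl)silyl]oxy-1-[(2S,3S)-3-[(3E)-4,8-dimethylnona-3,7-dienyl]-3-methyloxiran-2-yl]-3,7,11-trimethyltrideca-3,7,11-trienyl methanesulfonate
Product: 31 (2E,6E,10E,13E,15S,18E)-1-[tert-butyl(diphenyl)silyl]oxy-3,7,11,15,19,23-hexamethyltetracosa-2,6,10,13,18,22-hexaen-15-ol, via secondary iodide 30 (not isolated)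
Conditions: NaI (10 equiv), Zn dust (10 equiv), DMF, 70 °C; (E)-isomer purified on AgNO3-impregnated silica if needed
Reagents that add atoms: none
Why: Finkelstein exchange and zinc-mediated reductive elimination (the reductive epoxide opening of step 12) expel the epoxide oxygen from C23' with the tertiary C–O bond at C24' kept (S), and because the organozinc centre is not configurationally fixed both epimers funnel to the sterically favoured (E)-alkene.

Step 25
Reactants: 31 (2E,6E,10E,13E,15S,18E)-1-[tert-butyl(diphenyl)silyl]oxy-3,7,11,15,19,23-hexamethyltetracosa-2,6,10,13,18,22-hexaen-15-ol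
Product: 32 (2E,6E,10E,13E,15S,18E)-3,7,11,15,19,23-hexamethyltetracosa-2,6,10,13,18,22-hexaene-1,15-diol
Conditions: Bu4NF (1.5 equiv), THF, 0 °C → rt
Reagents that add atoms: none
Why: Fluoride-induced desilylation frees the primary allylic alcohol under conditions that leave the tertiary allylic alcohol and the skipped diene alone.

Step 26
Reactants: 32 (2E,6E,10E,13E,15S,18E)-3,7,11,15,19,23-hexamethyltetracosa-2,6,10,13,18,22-hexaene-1,15-diol
Product: 34 (2E,6E,10E,13E,15S,18E)-1-bromo-3,7,11,15,19,23-hexamethyltetracosa-2,6,10,13,18,22-hexaen-15-ol, via primary allylic mesylate 33 (not isolated)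
Conditions: MsCl (1.1 equiv), Et3N, THF, −40 °C; then LiBr (5 equiv), −40 → 0 °C; used crude
Reagents that add atoms: lithium bromide [Li+].[Br-]
Why: The primary hydroxyl is mesylated far faster than the hindered tertiary one and SN2 displacement by bromide then gives the allylic bromide without transposition.

Step 27
Reactants: 34 (2E,6E,10E,13E,15S,18E)-1-bromo-3,7,11,15,19,23-hexamethyltetracosa-2,6,10,13,18,22-hexaen-15-ol
Product: 35 (2E,6E,10E,13E,15S,18E)-3,7,11,15,19,23-hexamethyl-1-(4-methylphenyl)sulfonyltetracosa-2,6,10,13,18,22-hexaen-15-ol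
Conditions: TolSO2Na (1.5 equiv), DMF, rt
Reagents that add atoms: sodium 4-methylbenzenesulfinate [Na+].Cc1ccc(cc1)S([O-])=O
Why: SN2 S-alkylation of the sulfinate gives the stable allylic sulfone with the (E)-alkene unchanged.

Step 28
Reactants: 35 (2E,6E,10E,13E,15S,18E)-3,7,11,15,19,23-hexamethyl-1-(4-methylphenyl)sulfonyltetracosa-2,6,10,13,18,22-hexaen-15-ol
Product: 36 triethyl-[(2E,6E,10E,13E,15S,18E)-3,7,11,15,19,23-hexamethyl-1-(4-methylphenyl)sulfonyltetracosa-2,6,10,13,18,22-hexaen-15-yl]oxysilane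
Conditions: Et3SiOTf (1.5 equiv), 2,6-lutidine (2.5 equiv), CH2Cl2, −78 → 0 °C
Reagents that add atoms: triethylsilyl trifluoromethanesulfonate CC[Si](CC)(CC)OS(=O)(=O)C(F)(F)F
Why: Silyl triflate with a hindered base protects the tertiary alcohol so that only the sulfone α-carbon is deprotonated in the coupling.

Step 29
Reactants: 36 triethyl-[(2E,6E,10E,13E,15S,18E)-3,7,11,15,19,23-hexamethyl-1-(4-methylphenyl)sulfonyltetracosa-2,6,10,13,18,22-hexaen-15-yl]oxysilane; 21 [(2S)-2-[(3E,7E)-9-bromo-4,8-dimethylnona-3,7-dienyl]-2,7,8-trimethylchroman-6-yl]oxy-tri(propan-2-yl)silane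
Product: 38 [(2S)-2-[(3E,7E,11E,15E,19E,22E,24S,27E)-4,8,12,16,20,24,28,32-octamethyl-10-(4-methylphenyl)sulfonyl-24-triethylsilyloxytritriaconta-3,7,11,15,19,22,27,31-octaenyl]-2,7,8-trimethylchroman-6-yl]oxy-tri(propan-2-yl)silane (C10' epimers), via lithiated sulfone 37 (not isolated)
Conditions: n-BuLi (1.05 equiv), THF/DMPU, −78 °C, 30 min; then 21 (1.0 equiv), −78 → −30 °C
Reagents that add atoms: none
Why: SN2 alkylation of the sulfone-stabilised allylic carbanion at its α-carbon by the primary allylic bromide (Julia-type polyprenyl sulfone coupling) forms C9'–C10' without touching any alkene geometry.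

Step 30
Reactants: 38 [(2S)-2-[(3E,7E,11E,15E,19E,22E,24S,27E)-4,8,12,16,20,24,28,32-octamethyl-10-(4-methylphenyl)sulfonyl-24-triethylsilyloxytritriaconta-3,7,11,15,19,22,27,31-octaenyl]-2,7,8-trimethylchroman-6-yl]oxy-tri(propan-2-yl)silane
Product: 39 [(2S)-2-[(3E,7E,11E,15E,19E,22E,24S,27E)-4,8,12,16,20,24,28,32-octamethyl-24-triethylsilyloxytritriaconta-3,7,11,15,19,22,27,31-octaenyl]-2,7,8-trimethylchroman-6-yl]oxy-tri(propan-2-yl)silane
Conditions: PdCl2(dppp) (10 mol%), LiBHEt3 (3 equiv), THF, 0 °C → rt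
Reagents that add atoms: none
Why: Palladium-catalysed reductive desulfonylation ionises the allylic sulfone to a π-allyl complex of zerovalent palladium origin and hydride is delivered to the less substituted terminus, removing the sulfone without shifting or isomerising the (E)-alkene.

Step 31
Reactants: 39 [(2S)-2-[(3E,7E,11E,15E,19E,22E,24S,27E)-4,8,12,16,20,24,28,32-octamethyl-24-triethylsilyloxytritriaconta-3,7,11,15,19,22,27,31-octaenyl]-2,7,8-trimethylchroman-6-yl]oxy-tri(propan-2-yl)silane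
Product: 40 (2S)-2-[(3E,7E,11E,15E,19E,22E,24S,27E)-24-hydroxy-4,8,12,16,20,24,28,32-octamethyltritriaconta-3,7,11,15,19,22,27,31-octaenyl]-2,7,8-trimethylchroman-6-ol
Conditions: Bu4NF (4 equiv), degassed THF, Ar, 0 → 40 °C; aq. NH4Cl
Reagents that add atoms: none
Why: Fluoride cleaves the aryl and the tertiary silyl ether in one non-acidic operation that spares the ionisable tertiary allylic alcohol, the skipped diene and the oxidation-prone chromanol.

**Compound list**
1 | (2E,6E)-farnesol [(2E,6E)-3,7,11-trimethyldodeca-2,6,10-trien-1-ol] | CC(C)=CCC/C(C)=C/CC/C(C)=C/CO | starting material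
2 | (2E,6E)-farnesyl acetate | CC(C)=CCC/C(C)=C/CC/C(C)=C/COC(C)=O | intermediate
3 | (2E,6E,10E)-12-hydroxy-3,7,11-trimethyldodeca-2,6,10-trienyl acetate | OC/C(C)=C/CC/C(C)=C/CC/C(C)=C/COC(C)=O | intermediate
4 | 2,3-dimethylphenol | Cc1cccc(O)c1C | starting material
5 | 2,3-dimethyl-4-nitrosophenol | Cc1c(C)c(N=O)ccc1O | intermediate
6 | 4-amino-2,3-dimethylphenol | Cc1c(C)c(N)ccc1O | intermediate
7 | 2,3-dimethyl-4-[tri(propan-2-yl)silyloxy]aniline | Cc1c(C)c(N)ccc1O[Si](C(C)C)(C(C)C)C(C)C | intermediate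
8 | 6-iodo-2,3-dimethyl-4-[tri(propan-2-yl)silyloxy]aniline | Cc1c(C)c(N)c(I)cc1O[Si](C(C)C)(C(C)C)C(C)C | intermediate
9 | 6-iodo-2,3-dimethyl-4-[tri(propan-2-yl)silyloxy]benzenediazonium bromide (not isolated) | Cc1c(C)c([N+]#N)c(I)cc1O[Si](C(C)C)(C(C)C)C(C)C.[Br-] | intermediate
10 | (4-bromo-5-iodo-2,3-dimethylphenoxy)tri(propan-2-yl)silane | Cc1c(C)c(Br)c(I)cc1O[Si](C(C)C)(C(C)C)C(C)C | intermediate
11 | (2E,6E,10E)-12-acetoxy-2,6,10-trimethyldodeca-2,6,10-trienyl pivalate | CC(C)(C)C(=O)OC/C(C)=C/CC/C(C)=C/CC/C(C)=C/COC(C)=O | intermediate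
12 | (2E,6E,10E)-12-hydroxy-2,6,10-trimethyldodeca-2,6,10-trienyl pivalate | CC(C)(C)C(=O)OC/C(C)=C/CC/C(C)=C/CC/C(C)=C/CO | intermediate
13 | (2E,6E)-9-[(2S,3S)-3-(hydroxymethyl)-2-methyloxiran-2-yl]-2,6-dimethylnona-2,6-dienyl pivalate | OC[C@@H]1O[C@@]1(C)CC/C=C(C)/CC/C=C(C)/COC(=O)C(C)(C)C | intermediate
14 | (2E,6E)-9-[(2S,3R)-3-(iodomethyl)-2-methyloxiran-2-yl]-2,6-dimethylnona-2,6-dienyl pivalate | IC[C@@H]1O[C@@]1(C)CC/C=C(C)/CC/C=C(C)/COC(=O)C(C)(C)C | intermediate
15 | (2E,6E,10S)-10-hydroxy-2,6,10-trimethyldodeca-2,6,11-trienyl pivalate | C=C[C@@](C)(O)CC/C=C(C)/CC/C=C(C)/COC(=O)C(C)(C)C | intermediate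
16 | (2E,6E,10R)-12-(9-borabicyclo[3.3.1]nonan-9-yl)-10-hydroxy-2,6,10-trimethyldodeca-2,6-dienyl pivalate (same spatial arrangement as 15; not isolated) | C1CCC2CCCC1B2CC[C@@](C)(O)CC/C=C(C)/CC/C=C(C)/COC(=O)C(C)(C)C | intermediate
17 | (2E,6E,10S)-12-[2-bromo-3,4-dimethyl-5-[tri(propan-2-yl)silyloxy]phenyl]-10-hydroxy-2,6,10-trimethyldodeca-2,6-dienyl pivalate | Cc1c(C)c(O[Si](C(C)C)(C(C)C)C(C)C)cc(CC[C@@](C)(O)CC/C=C(C)/CC/C=C(C)/COC(=O)C(C)(C)C)c1Br | intermediate
18 | (2E,6E)-2,6-dimethyl-9-[(2S)-2,7,8-trimethyl-6-[tri(propan-2-yl)silyloxy]chroman-2-yl]nona-2,6-dienyl pivalate | CC(C)(C)C(=O)OC/C(C)=C/CC/C(C)=C/CC[C@@]1(C)CCc2cc(O[Si](C(C)C)(C(C)C)C(C)C)c(C)c(C)c2O1 | intermediate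
19 | (2E,6E)-2,6-dimethyl-9-[(2S)-2,7,8-trimethyl-6-[tri(propan-2-yl)silyloxy]chroman-2-yl]nona-2,6-dien-1-ol | OC/C(C)=C/CC/C(C)=C/CC[C@@]1(C)CCc2cc(O[Si](C(C)C)(C(C)C)C(C)C)c(C)c(C)c2O1 | intermediate
20 | methanesulfonate of 19 (not isolated) | CS(=O)(=O)OC/C(C)=C/CC/C(C)=C/CC[C@@]1(C)CCc2cc(O[Si](C(C)C)(C(C)C)C(C)C)c(C)c(C)c2O1 | intermediate
21 | [(2S)-2-[(3E,7E)-9-bromo-4,8-dimethylnona-3,7-dienyl]-2,7,8-trimethylchroman-6-yl]oxy-tri(propan-2-yl)silane | BrC/C(C)=C/CC/C(C)=C/CC[C@@]1(C)CCc2cc(O[Si](C(C)C)(C(C)C)C(C)C)c(C)c(C)c2O1 | intermediate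
22 | (2E,6E,10E)-12-chloro-3,7,11-trimethyldodeca-2,6,10-trienyl acetate | ClC/C(C)=C/CC/C(C)=C/CC/C(C)=C/COC(C)=O | intermediate
23 | (2E,6E,10E)-12-chloro-3,7,11-trimethyldodeca-2,6,10-trien-1-ol | ClC/C(C)=C/CC/C(C)=C/CC/C(C)=C/CO | intermediate
24 | tert-butyl-[(2E,6E,10E)-12-chloro-3,7,11-trimethyldodeca-2,6,10-trienoxy]diphenylsilane | ClC/C(C)=C/CC/C(C)=C/CC/C(C)=C/CO[Si](c1ccccc1)(c1ccccc1)C(C)(C)C | intermediate
25 | [(2S,3S)-3-[(3E)-4,8-dimethylnona-3,7-dienyl]-3-methyloxiran-2-yl]methanol [(2S,3S)-2,3-epoxyfarnesol] | OC[C@@H]1O[C@@]1(C)CC/C=C(C)/CCC=C(C)C | intermediate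
26 | (2R,3S)-3-[(3E)-4,8-dimethylnona-3,7-dienyl]-3-methyloxirane-2-carbaldehyde | O=C[C@@H]1O[C@@]1(C)CC/C=C(C)/CCC=C(C)C | intermediate
27 | chloro-[(2E,6E,10E)-12-[tert-butyl(diphenyl)silyl]oxy-2,6,10-trimethyldodeca-2,6,10-trienyl]barium (not isolated) | Cl[Ba]C/C(C)=C/CC/C(C)=C/CC/C(C)=C/CO[Si](c1ccccc1)(c1ccccc1)C(C)(C)C | intermediate
28 | (3E,7E,11E)-13-[tert-butyl(diphenyl)silyl]oxy-1-[(2S,3S)-3-[(3E)-4,8-dimethylnona-3,7-dienyl]-3-methyloxiran-2-yl]-3,7,11-trimethyltrideca-3,7,11-trien-1-ol (both C1 epimers, anti major) | CC(C)(C)[Si](OC/C=C(C)/CC/C=C(C)/CC/C=C(C)/CC(O)[C@@H]1O[C@@]1(C)CC/C=C(C)/CCC=C(C)C)(c1ccccc1)c1ccccc1 | intermediate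
29 | methanesulfonate of 28 (both C1 epimers) | CC(C)(C)[Si](OC/C=C(C)/CC/C=C(C)/CC/C=C(C)/CC(OS(C)(=O)=O)[C@@H]1O[C@@]1(C)CC/C=C(C)/CCC=C(C)C)(c1ccccc1)c1ccccc1 | intermediate
30 | tert-butyl-[(2E,6E,10E)-13-[(2R,3S)-3-[(3E)-4,8-dimethylnona-3,7-dienyl]-3-methyloxiran-2-yl]-13-iodo-3,7,11-trimethyltrideca-2,6,10-trienoxy]diphenylsilane (both C13 epimers; not isolated) | CC(C)(C)[Si](OC/C=C(C)/CC/C=C(C)/CC/C=C(C)/CC(I)[C@@H]1O[C@@]1(C)CC/C=C(C)/CCC=C(C)C)(c1ccccc1)c1ccccc1 | intermediate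
31 | (2E,6E,10E,13E,15S,18E)-1-[tert-butyl(diphenyl)silyl]oxy-3,7,11,15,19,23-hexamethyltetracosa-2,6,10,13,18,22-hexaen-15-ol | CC(C)(C)[Si](OC/C=C(C)/CC/C=C(C)/CC/C=C(C)/C/C=C/[C@@](C)(O)CC/C=C(C)/CCC=C(C)C)(c1ccccc1)c1ccccc1 | intermediate
32 | (2E,6E,10E,13E,15S,18E)-3,7,11,15,19,23-hexamethyltetracosa-2,6,10,13,18,22-hexaene-1,15-diol | OC/C=C(C)/CC/C=C(C)/CC/C=C(C)/C/C=C/[C@@](C)(O)CC/C=C(C)/CCC=C(C)C | intermediate
33 | 1-methanesulfonate of 32 (not isolated) | CS(=O)(=O)OC/C=C(C)/CC/C=C(C)/CC/C=C(C)/C/C=C/[C@@](C)(O)CC/C=C(C)/CCC=C(C)C | intermediate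
34 | (2E,6E,10E,13E,15S,18E)-1-bromo-3,7,11,15,19,23-hexamethyltetracosa-2,6,10,13,18,22-hexaen-15-ol | BrC/C=C(C)/CC/C=C(C)/CC/C=C(C)/C/C=C/[C@@](C)(O)CC/C=C(C)/CCC=C(C)C | intermediate
35 | (2E,6E,10E,13E,15S,18E)-3,7,11,15,19,23-hexamethyl-1-(4-methylphenyl)sulfonyltetracosa-2,6,10,13,18,22-hexaen-15-ol | Cc1ccc(cc1)S(=O)(=O)C/C=C(C)/CC/C=C(C)/CC/C=C(C)/C/C=C/[C@@](C)(O)CC/C=C(C)/CCC=C(C)C | intermediate
36 | triethyl-[(2E,6E,10E,13E,15S,18E)-3,7,11,15,19,23-hexamethyl-1-(4-methylphenyl)sulfonyltetracosa-2,6,10,13,18,22-hexaen-15-yl]oxysilane | Cc1ccc(cc1)S(=O)(=O)C/C=C(C)/CC/C=C(C)/CC/C=C(C)/C/C=C/[C@@](C)(O[Si](CC)(CC)CC)CC/C=C(C)/CCC=C(C)C | intermediate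
37 | 1-lithio derivative of 36 (sulfone α-carbanion; not isolated) | Cc1ccc(cc1)S(=O)(=O)C([Li])/C=C(C)/CC/C=C(C)/CC/C=C(C)/C/C=C/[C@@](C)(O[Si](CC)(CC)CC)CC/C=C(C)/CCC=C(C)C | intermediate
38 | [(2S)-2-[(3E,7E,11E,15E,19E,22E,24S,27E)-4,8,12,16,20,24,28,32-octamethyl-10-(4-methylphenyl)sulfonyl-24-triethylsilyloxytritriaconta-3,7,11,15,19,22,27,31-octaenyl]-2,7,8-trimethylchroman-6-yl]oxy-tri(propan-2-yl)silane (both C10' epimers) | Cc1ccc(cc1)S(=O)(=O)C(C/C(C)=C/CC/C(C)=C/CC[C@@]1(C)CCc2cc(O[Si](C(C)C)(C(C)C)C(C)C)c(C)c(C)c2O1)/C=C(C)/CC/C=C(C)/CC/C=C(C)/C/C=C/[C@@](C)(O[Si](CC)(CC)CC)CC/C=C(C)/CCC=C(C)C | intermediate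
39 | [(2S)-2-[(3E,7E,11E,15E,19E,22E,24S,27E)-4,8,12,16,20,24,28,32-octamethyl-24-triethylsilyloxytritriaconta-3,7,11,15,19,22,27,31-octaenyl]-2,7,8-trimethylchroman-6-yl]oxy-tri(propan-2-yl)silane | CC(C)=CCC/C(C)=C/CC[C@](C)(O[Si](CC)(CC)CC)/C=C/C/C(C)=C/CC/C(C)=C/CC/C(C)=C/CC/C(C)=C/CC/C(C)=C/CC[C@@]1(C)CCc2cc(O[Si](C(C)C)(C(C)C)C(C)C)c(C)c(C)c2O1 | intermediate
40 | (2S)-2-[(3E,7E,11E,15E,19E,22E,24S,27E)-24-hydroxy-4,8,12,16,20,24,28,32-octamethyltritriaconta-3,7,11,15,19,22,27,31-octaenyl]-2,7,8-trimethylchroman-6-ol (CNP0323443.2) | CC(C)=CCC/C(C)=C/CC[C@](C)(O)/C=C/C/C(C)=C/CC/C(C)=C/CC/C(C)=C/CC/C(C)=C/CC/C(C)=C/CC[C@@]1(C)CCc2cc(O)c(C)c(C)c2O1 | target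

**Totals and risks**

Total step count: 31. Longest linear sequence: 15 steps (1 → 2 → 3 → 22 → 23 → 24 → 28 → 29 → 31 → 32 → 34 → 35 → 36 → 38 → 39 → 40).

The three steps most likely to fail:

Step 22 (allylbarium addition). The risks are incomplete α-selectivity, loss of (E) geometry if the reagent warms, and the need for strictly anhydrous, freshly made barium. The fallback makes the same C21'–C22' bond by alkyne alkylation and sets out from 25 and 24. PPh3/CCl4 with NaHCO3 converts 25 into the epoxy chloride F1. n-BuLi (3 equiv, THF, −78 → −30 °C) then effects double elimination to the propargylic alcohol F2, with the (S) C–O bond untouched. Copper-catalysed coupling (CuI, NaI, K2CO3, DMF, rt) of the terminal alkyne with chloride 24 gives the skipped enynol F3. Hydroxyl-directed trans-hydroalumination with NaAlH2(OCH2CH2OMe)2 in THF reduces the propargylic alcohol to the (E)-alkene. The route is rejoined at 31, steps 22 to 24 being bypassed.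

Step 24 (NaI/Zn reductive opening). The risks are slow substitution at the hindered secondary mesylate and an E/Z mixture. The fallback sets out from 28. Dess–Martin oxidation gives the epoxy ketone F4, which removes the epimer problem. Wharton transposition (N2H4·H2O, AcOH cat., MeOH, 0 °C → rt) then turns the epoxy ketone into the transposed tertiary allylic alcohol with loss of N2 and with the C24'–O bond intact. The (E)-isomer is expected to predominate and is purified on AgNO3-impregnated silica. The route is rejoined at 31.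

Step 14 (Pd-catalysed ring closure). The aryl bromide is electron-rich and flanked on both sides, so oxidative addition and C–O reductive elimination may stall. The fallback sets out from 8 and 16 and replaces the bromide by a diazonium leaving group. Suzuki coupling of borane 16 with iodoaniline 8 (conditions of step 13) gives the amino alcohol F5. t-BuONO with TsOH in MeCN at 0 °C gives the diazonium tosylate F6, which is not isolated. On warming to 50 °C it loses N2 and the aryl cation is captured by the tertiary hydroxyl through a six-membered transition state (dediazoniative etherification). The alkyl C–O bond is again untouched, so C2 stays (S). The route is rejoined at 18, and step 7 is then not needed.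

**Further compounds**
F1 | step 22 | (2S,3R)-3-(chloromethyl)-2-[(3E)-4,8-dimethylnona-3,7-dienyl]-2-methyloxirane | ClC[C@@H]1O[C@@]1(C)CC/C=C(C)/CCC=C(C)C
F2 | step 22 | (3S,6E)-3,7,11-trimethyldodeca-6,10-dien-1-yn-3-ol | C#C[C@@](C)(O)CC/C=C(C)/CCC=C(C)C
F3 | step 22 | (2E,6E,10E,15S,18E)-1-[tert-butyl(diphenyl)silyl]oxy-3,7,11,15,19,23-hexamethyltetracosa-2,6,10,18,22-pentaen-13-yn-15-ol | CC(C)(C)[Si](OC/C=C(C)/CC/C=C(C)/CC/C=C(C)/CC#C[C@@](C)(O)CC/C=C(C)/CCC=C(C)C)(c1ccccc1)c1ccccc1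
F4 | step 24 | (3E,7E,11E)-13-[tert-butyl(diphenyl)silyl]oxy-1-[(2R,3S)-3-[(3E)-4,8-dimethylnona-3,7-dienyl]-3-methyloxiran-2-yl]-3,7,11-trimethyltrideca-3,7,11-trien-1-one | CC(C)(C)[Si](OC/C=C(C)/CC/C=C(C)/CC/C=C(C)/CC(=O)[C@@H]1O[C@@]1(C)CC/C=C(C)/CCC=C(C)C)(c1ccccc1)c1ccccc1
F5 | step 14 | (2E,6E,10S)-12-[2-amino-3,4-dimethyl-5-[tri(propan-2-yl)silyloxy]phenyl]-10-hydroxy-2,6,10-trimethyldodeca-2,6-dienyl pivalate | Cc1c(C)c(O[Si](C(C)C)(C(C)C)C(C)C)cc(CC[C@@](C)(O)CC/C=C(C)/CC/C=C(C)/COC(=O)C(C)(C)C)c1N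
F6 | step 14 | 2-[(3S,6E,10E)-3-hydroxy-3,7,11-trimethyl-12-(pivaloyloxy)dodeca-6,10-dienyl]-5,6-dimethyl-4-[tri(propan-2-yl)silyloxy]benzenediazonium 4-methylbenzenesulfonate | Cc1c(C)c(O[Si](C(C)C)(C(C)C)C(C)C)cc(CC[C@@](C)(O)CC/C=C(C)/CC/C=C(C)/COC(=O)C(C)(C)C)c1[N+]#N.Cc1ccc(cc1)S(=O)(=O)[O-]
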